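(Readings and results are simulated with constants of no real substance; the scatter is artificial.)

In this flask, free monomer is charged at 0.054 M, against 54 µM of initiator and 27 µM of radical scavenger, so the scavenger amounts to 0.0500% of the monomer. The earlier runs show where the monomer goes.

| flask | free monomer | initiator | radical scavenger | remark | time |
|---|---|---|---|---|---|
| Thursday's | 0.076 M | 54 µM | 27 µM | run made earlier |  |
| Tuesday's | 0.12 M | 54 µM | 27 µM | run made earlier |  |
| Saturday's | 0.054 M | 27 µM | 27 µM | run made earlier |  |
| flask | 0.054 M | 54 µM | 27 µM |  | 25 h |

| run | time / h | homo dimer / % | monomer in chains / % |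
|---|---|---|---|
| Thursday's | 4.00 | 29 | 0 |
| Thursday's | 8.00 | 41 | 0 |
| Thursday's | 12.0 | 56 | 1 |
| Thursday's | 15.0 | 60 | 1 |
| Tuesday's | 1.33 | 16 | 0 |
| Tuesday's | 3.00 | 32 | 2 |
| Tuesday's | 6.00 | 50 | 0 |
| Tuesday's | 15.0 | 71 | 0 |
| Saturday's | 1.33 | 10 | 1 |
| Saturday's | 3.00 | 17 | 0 |
| Saturday's | 6.00 | 28 | 0 |
| Saturday's | 15.0 | 53 | 0 |

(standard deviation of a reading: 1.5 percentage points)

- percent here means free monomer units held: one homo dimer counts as two

* amount of homo dimer in percent of the free monomer charged, at 80 min, 6.0 h and 25 h

The last rows, at 15.0 h, can be read side by side. Tuesday's run holds 71% as homo dimer, Thursday's 60% and Saturday's 53%, in the order of their monomer charges, though Saturday's run also has less initiator. Monomer in chains reads 0%, 1% and 0% in those rows, within the scatter of 1.5 percentage points.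

If free monomer goes by second-order pairing, the dimer share divided by the free share grows in step with time t and with the charge. One quantity then describes a flask: the pairing half-time τ, when dimer share equals free share, which varies inversely with the charge. It equals t times free share over dimer share.

Scaled to this flask's charge, Tuesday's last row gives 13.6 h, Thursday's 14.1 h and Saturday's 13.3 h. Saturday's run, with half the initiator of the other two, shows no longer τ. The mean of these three values, read from scattered readings, gives the pairing half-time τ for this flask as 13.7 h.

The dimer share is then t/(t+τ), which gives 8.89% at 80 min, 30.5% at 6.0 h and 64.7% at 25 h. That last time lies past the last reading of the earlier runs, at 15.0 h.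

The forecast, 8.7%, 30% and 64%, stands a little lower than this reckoning at each time, and it opens with “Every run fits simple second-order dimerisation”.

This flask gives 8.80%, 30.3% and 64.4%, and at 25.0 h it still holds 57% of its radical scavenger, with monomer in chains at 0.0225%.

    initiator → 2 initiating radical (k = 0.00460 h⁻¹)
    free monomer + initiating radical → growing radical + monomer in chains (k = 39000 M⁻¹ s⁻¹)
    free monomer + growing radical → monomer in chains + growing radical, rate k3*[growing radical]*[free monomer] (k = 2.10 × 10⁶ M⁻¹ h⁻¹)
    2 growing radical → dead chain (k = 1.40 × 10⁶ M⁻¹ s⁻¹)
    2 free monomer → homo dimer (k = 0.670 M⁻¹ h⁻¹)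
    growing radical + radical scavenger → ended chains (k = 2.50 × 10⁷ M⁻¹ s⁻¹)

Carried to 250 h, ten times the asked time, τ gives a dimer share of 94.8%. The same flask then holds less homo dimer, 87.7%, with radical scavenger at 0% and monomer in chains at 11.0%.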